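The 1,2-dioxane of the target joins its two fully substituted carbons, C3 and C6, twice: through the O1–O2 peroxide and through the unfunctionalised C4–C5 ethano bridge. That bridge is read as a reduced ring alkene and cut at C4–C5. The key step is a ring-closing metathesis that joins two vinyl groups across the peroxide and closes the six-membered 3,6-dihydro-1,2-dioxine in one operation. Its precursor is an unsymmetrical bis(tertiary allylic) peroxide that already carries both stereocentres, each set from a Sharpless epoxide by backside attack of a peroxide oxygen. The acid arm travels as a silyl-protected primary alcohol.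

Key step: step 11

Remark: the arm is carried as a tert-butyldiphenylsilyl ether, chosen because steps 7 and 8 run under acid catalysis that a smaller silyl ether would not survive; bromide 8 is assumed to be a catalogue compound (otherwise one step from 3-bromopropan-1-ol and tBuPh2SiCl).

Step 1
Reactants: 1 (8-bromooctyl)benzene; 2 ethyl but-2-ynoate
Product: 5 ethyl (2E)-3-methyl-11-phenylundec-2-enoate, via (8-phenyloctyl)magnesium bromide 3 (not isolated), via (8-phenyloctyl)copper 4 (not isolated)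
Conditions: Mg, THF, rt; CuBr·SMe2 (1 equiv), THF, −78 → −40 °C; 2, −78 °C; aq NH4Cl at −78 °C
Reagents that add atoms: none
Why: Organocopper conjugate addition to an acetylenic ester (carbocupration) is a syn addition, so the new chain ends up trans to the ester and the cold proton quench should preserve the E alkene.

Step 2
Reactants: 5 ethyl (2E)-3-methyl-11-phenylundec-2-enoate
Product: 6 (2E)-3-methyl-11-phenylundec-2-en-1-ol
Conditions: iBu2AlH (2.2 equiv), CH2Cl2, −78 → 0 °C; aq Rochelle salt
Reagents that add atoms: none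
Why: Ester reduction with iBu2AlH at low temperature gives the allylic alcohol by 1,2-reduction and leaves the trisubstituted alkene and its geometry alone.

Step 3
Reactants: 6 (2E)-3-methyl-11-phenylundec-2-en-1-ol
Product: 7 [(2R,3R)-3-methyl-3-(8-phenyloctyl)oxiran-2-yl]methanol
Conditions: Ti(OiPr)4 (10 mol%), D-(−)-diethyl tartrate (12 mol%), tBuOOH (2 equiv, in decane), 4 Å MS, CH2Cl2, −20 °C
Reagents that add atoms: tert-butyl hydroperoxide, CC(C)(C)OO
Why: Sharpless asymmetric epoxidation: the Ti(OiPr)4–D-(−)-tartrate catalyst binds the allylic alcohol and delivers the peroxide oxygen to one alkene face, which for an E-3-methyl allylic alcohol gives the (2R,3R)-epoxide.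

Step 4
Reactants: 8 (3-bromopropoxy)(tert-butyl)diphenylsilane; 2 ethyl but-2-ynoate
Product: 11 ethyl (2E)-6-[(tert-butyldiphenylsilyl)oxy]-3-methylhex-2-enoate, via {3-[(tert-butyldiphenylsilyl)oxy]propyl}magnesium bromide 9 (not isolated), via {3-[(tert-butyldiphenylsilyl)oxy]propyl}copper 10 (not isolated)
Conditions: Mg, THF, rt; CuBr·SMe2 (1 equiv), THF, −78 → −40 °C; 2, −78 °C; aq NH4Cl at −78 °C
Reagents that add atoms: none
Why: The same carbocupration as in step 1; a 3-silyloxypropyl Grignard reagent is stable because the silyloxy group is a poor leaving group, and syn addition again gives the E ester.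

Step 5
Reactants: 11 ethyl (2E)-6-[(tert-butyldiphenylsilyl)oxy]-3-methylhex-2-enoate
Product: 12 (2E)-6-[(tert-butyldiphenylsilyl)oxy]-3-methylhex-2-en-1-ol
Conditions: iBu2AlH (2.2 equiv), CH2Cl2, −78 → 0 °C; aq Rochelle salt
Reagents that add atoms: none
Why: Ester reduction with iBu2AlH as in step 2; the silyl ether is inert to the hydride.

Step 6
Reactants: 12 (2E)-6-[(tert-butyldiphenylsilyl)oxy]-3-methylhex-2-en-1-ol
Product: 13 [(2R,3R)-3-{3-[(tert-butyldiphenylsilyl)oxy]propyl}-3-methyloxiran-2-yl]methanol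
Conditions: Ti(OiPr)4 (10 mol%), D-(−)-diethyl tartrate (12 mol%), tBuOOH (2 equiv, in decane), 4 Å MS, CH2Cl2, −20 °C
Reagents that add atoms: tert-butyl hydroperoxide, CC(C)(C)OO
Why: Sharpless asymmetric epoxidation as in step 3, with the same D-(−)-tartrate and therefore the same (2R,3R) sense; the remote silyl ether does not interfere.

Step 7
Reactants: 13 [(2R,3R)-3-{3-[(tert-butyldiphenylsilyl)oxy]propyl}-3-methyloxiran-2-yl]methanol
Product: 14 (2R,3S)-6-[(tert-butyldiphenylsilyl)oxy]-3-hydroperoxy-3-methylhexane-1,2-diol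
Conditions: H2O2 (anhydrous, in Et2O, 10 equiv), H3PMo12O40 (2 mol%), Et2O, 0 °C → rt, behind a shield
Reagents that add atoms: hydrogen peroxide, OO
Why: Acid-catalysed perhydrolysis of a trisubstituted epoxide: H2O2 opens the more substituted C3–O bond from the rear, so C3 is inverted from R to S, and the large excess of H2O2 should outrun the hindered silyl ether oxygen and the hydroxyl groups.

Step 8
Reactants: 14 (2R,3S)-6-[(tert-butyldiphenylsilyl)oxy]-3-hydroperoxy-3-methylhexane-1,2-diol; 7 [(2R,3R)-3-methyl-3-(8-phenyloctyl)oxiran-2-yl]methanol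
Product: 15 (2R,3S)-3-{[(2R,3S)-6-[(tert-butyldiphenylsilyl)oxy]-1,2-dihydroxy-3-methylhexan-3-yl]peroxy}-3-methyl-11-phenylundecane-1,2-diol
Conditions: 7 (1 equiv), 14 (2 equiv, excess recovered), H3PMo12O40 (5 mol%), 4 Å MS, CH2Cl2–Et2O, 0 °C → rt
Reagents that add atoms: none
Why: Acid-catalysed opening of a trisubstituted epoxide by an alkyl hydroperoxide: the OOH group of 14, more nucleophilic than its hydroxyl groups, should attack the tertiary carbon of 7 anti to the departing epoxide oxygen, which inverts that centre from R to S and creates the di-tertiary peroxide.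

Step 9
Reactants: 15 (2R,3S)-3-{[(2R,3S)-6-[(tert-butyldiphenylsilyl)oxy]-1,2-dihydroxy-3-methylhexan-3-yl]peroxy}-3-methyl-11-phenylundecane-1,2-diol
Product: 16 (2S)-2-{[(2S)-5-[(tert-butyldiphenylsilyl)oxy]-2-methyl-1-oxopentan-2-yl]peroxy}-2-methyl-10-phenyldecanal
Conditions: NaIO4 (2.5 equiv), THF–pH 7 buffer, 0 °C → rt
Reagents that add atoms: none
Why: Periodate glycol cleavage removes C1 of each half as formaldehyde and leaves two aldehydes on fully substituted carbons, which cannot enolise or epimerise, while NaIO4 does not attack a dialkyl peroxide.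

Step 10
Reactants: 16 (2S)-2-{[(2S)-5-[(tert-butyldiphenylsilyl)oxy]-2-methyl-1-oxopentan-2-yl]peroxy}-2-methyl-10-phenyldecanal; 17 methyltriphenylphosphonium bromide
Product: 19 tert-butyl({(4S)-4-methyl-4-{[(3S)-3-methyl-11-phenylundec-1-en-3-yl]peroxy}hex-5-en-1-yl}oxy)diphenylsilane, via methylidenetriphenylphosphorane 18 (not isolated)
Conditions: 17 (2.6 equiv), KN(SiMe3)2 (2.4 equiv), THF, 0 °C; then 16, −78 → 0 °C
Reagents that add atoms: none
Why: Wittig methylenation of both α-peroxy aldehydes with the ylide; a di-tertiary peroxide has no hydrogen on its peroxide-bearing carbons for base-induced cleavage, and no stereocentre is touched.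

Step 11
Reactants: 19 tert-butyl({(4S)-4-methyl-4-{[(3S)-3-methyl-11-phenylundec-1-en-3-yl]peroxy}hex-5-en-1-yl}oxy)diphenylsilane
Product: 20 tert-butyl{3-[(3S,6S)-3,6-dimethyl-6-(8-phenyloctyl)-3,6-dihydro-1,2-dioxin-3-yl]propoxy}diphenylsilane
Conditions: second-generation Hoveyda–Grubbs catalyst (10 mol% in two portions), degassed toluene, 0.002 M, 50 °C, argon sparge; ethyl vinyl ether quench
Reagents that add atoms: none
Why: Proposed new method: the alkylidene formed from the catalyst should load on one vinyl group, undergo intramolecular [2+2] cycloaddition with the second vinyl group and cyclorevert to the ring alkene, each turnover releasing ethene (Chauvin cycle). The closest known reaction type is ring-closing metathesis of dienes whose two allylic carbons are fully substituted and joined through an ether oxygen, together with olefin metathesis run on substrates that contain dialkyl peroxides; closure across an O–O tether has not been shown. The ring is closed as a six-membered ring by forming the C4=C5 bond, and the ring enforces the cis alkene. No stereocentre is formed, and C3 and C6 are fully substituted and not touched by the alkylidene, so the configurations set in steps 7 and 8 should be carried through unchanged. The step needs cyclisation over oligomerisation and survival of the O–O bond: high dilution, the geminal substitution at both allylic carbons and the gauche C–O–O–C geometry favour closure, while a phosphine-free catalyst and the absence of hydrogen on the peroxide-bearing carbons remove the usual reductive and base-induced ways of breaking a peroxide.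

Step 12
Reactants: 20 tert-butyl{3-[(3S,6S)-3,6-dimethyl-6-(8-phenyloctyl)-3,6-dihydro-1,2-dioxin-3-yl]propoxy}diphenylsilane
Product: 21 tert-butyl{3-[(3S,6S)-3,6-dimethyl-6-(8-phenyloctyl)-1,2-dioxan-3-yl]propoxy}diphenylsilane
Conditions: KO2C–N=N–CO2K (excess, in portions), AcOH, MeOH–CH2Cl2, 0 °C → rt
Reagents that add atoms: none
Why: Diimide reduction transfers two hydrogens to the cis ring alkene in a concerted step and does not reduce the O–O bond, which catalytic hydrogenation would break.

Step 13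
Reactants: 21 tert-butyl{3-[(3S,6S)-3,6-dimethyl-6-(8-phenyloctyl)-1,2-dioxan-3-yl]propoxy}diphenylsilane
Product: 22 3-[(3S,6S)-3,6-dimethyl-6-(8-phenyloctyl)-1,2-dioxan-3-yl]propan-1-ol
Conditions: Bu4NF (1.5 equiv), AcOH (1.5 equiv), THF, rt
Reagents that add atoms: none
Why: Fluoride-induced desilylation driven by the Si–F bond; AcOH buffering keeps the medium near neutral, and the di-tertiary peroxide has no acidic α-hydrogen.

Step 14
Reactants: 22 3-[(3S,6S)-3,6-dimethyl-6-(8-phenyloctyl)-1,2-dioxan-3-yl]propan-1-ol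
Product: 23 3-[(3R,6S)-3,6-dimethyl-6-(8-phenyloctyl)-1,2-dioxan-3-yl]propanoic acid
Conditions: TEMPO (10 mol%), NaClO2 (2 equiv), NaOCl (2 mol%), MeCN–phosphate buffer (pH 6.7), 35 °C
Reagents that add atoms: sodium chlorite, [Na+].[O-]Cl=O
Why: TEMPO-catalysed oxidation with NaClO2 as the stoichiometric oxidant takes the primary alcohol through the aldehyde to the acid near neutral pH, conditions under which a dialkyl peroxide and the quaternary stereocentres are stable (the descriptor at C3 changes from S to R only because the CIP priorities change).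

Compound list
1 | (8-bromooctyl)benzene | BrCCCCCCCCc1ccccc1 | starting material
2 | ethyl but-2-ynoate | CC#CC(=O)OCC | starting material
3 | (8-phenyloctyl)magnesium bromide | Br[Mg]CCCCCCCCc1ccccc1 | intermediate
4 | (8-phenyloctyl)copper, as its MgBr2 complex | [Cu]CCCCCCCCc1ccccc1 | intermediate
5 | ethyl (2E)-3-methyl-11-phenylundec-2-enoate | CCOC(=O)/C=C(\C)CCCCCCCCc1ccccc1 | intermediate
6 | (2E)-3-methyl-11-phenylundec-2-en-1-ol | OC/C=C(\C)CCCCCCCCc1ccccc1 | intermediate
7 | [(2R,3R)-3-methyl-3-(8-phenyloctyl)oxiran-2-yl]methanol | OC[C@H]1O[C@]1(C)CCCCCCCCc1ccccc1 | intermediate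
8 | (3-bromopropoxy)(tert-butyl)diphenylsilane | BrCCCO[Si](c1ccccc1)(c1ccccc1)C(C)(C)C | starting material
9 | {3-[(tert-butyldiphenylsilyl)oxy]propyl}magnesium bromide | Br[Mg]CCCO[Si](c1ccccc1)(c1ccccc1)C(C)(C)C | intermediate
10 | {3-[(tert-butyldiphenylsilyl)oxy]propyl}copper, as its MgBr2 complex | [Cu]CCCO[Si](c1ccccc1)(c1ccccc1)C(C)(C)C | intermediate
11 | ethyl (2E)-6-[(tert-butyldiphenylsilyl)oxy]-3-methylhex-2-enoate | CCOC(=O)/C=C(\C)CCCO[Si](c1ccccc1)(c1ccccc1)C(C)(C)C | intermediate
12 | (2E)-6-[(tert-butyldiphenylsilyl)oxy]-3-methylhex-2-en-1-ol | OC/C=C(\C)CCCO[Si](c1ccccc1)(c1ccccc1)C(C)(C)C | intermediate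
13 | [(2R,3R)-3-{3-[(tert-butyldiphenylsilyl)oxy]propyl}-3-methyloxiran-2-yl]methanol | OC[C@H]1O[C@]1(C)CCCO[Si](c1ccccc1)(c1ccccc1)C(C)(C)C | intermediate
14 | (2R,3S)-6-[(tert-butyldiphenylsilyl)oxy]-3-hydroperoxy-3-methylhexane-1,2-diol | OC[C@@H](O)[C@@](C)(OO)CCCO[Si](c1ccccc1)(c1ccccc1)C(C)(C)C | intermediate
15 | (2R,3S)-3-{[(2R,3S)-6-[(tert-butyldiphenylsilyl)oxy]-1,2-dihydroxy-3-methylhexan-3-yl]peroxy}-3-methyl-11-phenylundecane-1,2-diol | OC[C@@H](O)[C@@](C)(OO[C@@](C)(CCCO[Si](c1ccccc1)(c1ccccc1)C(C)(C)C)[C@H](O)CO)CCCCCCCCc1ccccc1 | intermediate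
16 | (2S)-2-{[(2S)-5-[(tert-butyldiphenylsilyl)oxy]-2-methyl-1-oxopentan-2-yl]peroxy}-2-methyl-10-phenyldecanal | O=C[C@@](C)(OO[C@@](C)(CCCO[Si](c1ccccc1)(c1ccccc1)C(C)(C)C)C=O)CCCCCCCCc1ccccc1 | intermediate
17 | methyltriphenylphosphonium bromide | C[P+](c1ccccc1)(c1ccccc1)c1ccccc1.[Br-] | starting material
18 | methylidenetriphenylphosphorane | C=P(c1ccccc1)(c1ccccc1)c1ccccc1 | intermediate
19 | tert-butyl({(4S)-4-methyl-4-{[(3S)-3-methyl-11-phenylundec-1-en-3-yl]peroxy}hex-5-en-1-yl}oxy)diphenylsilane | C[C@](OO[C@@](C)(CCCO[Si](c1ccccc1)(c1ccccc1)C(C)(C)C)C=C)(CCCCCCCCc1ccccc1)C=C | intermediate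
20 | tert-butyl{3-[(3S,6S)-3,6-dimethyl-6-(8-phenyloctyl)-3,6-dihydro-1,2-dioxin-3-yl]propoxy}diphenylsilane | C[C@]1(CCCCCCCCc2ccccc2)C=C[C@](C)(CCCO[Si](c2ccccc2)(c3ccccc3)C(C)(C)C)OO1 | intermediate
21 | tert-butyl{3-[(3S,6S)-3,6-dimethyl-6-(8-phenyloctyl)-1,2-dioxan-3-yl]propoxy}diphenylsilane | C[C@]1(CCCCCCCCc2ccccc2)CC[C@](C)(CCCO[Si](c2ccccc2)(c3ccccc3)C(C)(C)C)OO1 | intermediate
22 | 3-[(3S,6S)-3,6-dimethyl-6-(8-phenyloctyl)-1,2-dioxan-3-yl]propan-1-ol | C[C@]1(CCCCCCCCc2ccccc2)CC[C@](C)(CCCO)OO1 | intermediate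
23 | 3-[(3R,6S)-3,6-dimethyl-6-(8-phenyloctyl)-1,2-dioxan-3-yl]propanoic acid | C[C@]1(CCCCCCCCc2ccccc2)CC[C@](C)(CCC(=O)O)OO1 | target

Total step count: 14. Longest linear sequence: 11 steps (steps 4 to 14).

Steps most likely to fail

1. Step 11, ring-closing metathesis across the peroxide. The alkylidene may fail to turn over on two vinyl groups that both sit on fully substituted carbons, or electron transfer from the metal may cleave the O–O bond, so that closure loses to oligomerisation or decomposition. The fallback forms the C4–C5 bond before any peroxide exists and closes the ring at oxygen, using only established reaction types. It sets out from ethyl but-2-ynoate 2 and comes back at target 23.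
 - Carbocupration of 2 with the organocopper made from (4-bromobut-1-yn-1-yl)trimethylsilane (Mg; CuBr·SMe2, THF, −78 °C) should give ethyl (2E)-3-methyl-7-(trimethylsilyl)hept-2-en-6-ynoate F1.
 - iBu2AlH should give (2E)-3-methyl-7-(trimethylsilyl)hept-2-en-6-yn-1-ol F2, and K2CO3 in MeOH should give (2E)-3-methylhept-2-en-6-yn-1-ol F3.
 - Zirconium-catalysed carboalumination (Me3Al, Cp2ZrCl2), then trapping of the alkenylalane with paraformaldehyde, should give (2E,6E)-3,6-dimethylocta-2,6-diene-1,8-diol F4.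
 - Twofold Sharpless epoxidation with L-(+)-diethyl tartrate should give (2S,3S,6S,7S)-2,3:6,7-diepoxy-3,6-dimethyloctane-1,8-diol F5.
 - About one equivalent of H2O2 with H3PMo12O40 should open one epoxide at its tertiary carbon; the hydroperoxide formed should open the second epoxide at its tertiary carbon in a 6-exo closure. Both openings are invertive and should give the C2-symmetric trans tetraol (1S,1′S)-1,1′-[(3R,6R)-3,6-dimethyl-1,2-dioxane-3,6-diyl]di(ethane-1,2-diol) F6.
 - NaIO4 should give (3R,6R)-3,6-dimethyl-1,2-dioxane-3,6-dicarbaldehyde F7.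
 - Wittig reaction with one equivalent of the ylide from (7-phenylheptyl)triphenylphosphonium bromide and NaN(SiMe3)2 should give (3R,6R)-3,6-dimethyl-6-[(1Z)-8-phenyloct-1-en-1-yl]-1,2-dioxane-3-carbaldehyde F8. This step is statistical, with recovery of F7.
 - The ylide from (carboxymethyl)triphenylphosphonium chloride and two equivalents of KOtBu should give (2E)-3-{(3R,6R)-3,6-dimethyl-6-[(1Z)-8-phenyloct-1-en-1-yl]-1,2-dioxan-3-yl}prop-2-enoic acid F9.
 - Diimide reduction of both disubstituted alkenes of F9 should give 23.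

2. Step 8, union of the two halves. The hindered tertiary hydroperoxide may attack the tertiary epoxide carbon too slowly, so that hydride shift, elimination or attack by hydroxyl groups takes over, or the opening may drift toward a carbocation and lose its inversion. The fallback replaces the epoxy alcohol by the matching 2,2-disubstituted oxetane, whose acid-promoted opening by alkyl hydroperoxides at the tertiary carbon is an established invertive reaction, and makes the vinyl group by elimination. It sets out from 7 and 14 and comes back at 19.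
 - NaAlH2(OCH2CH2OMe)2 should open 7 at C2 to give (3R)-3-methyl-11-phenylundecane-1,3-diol F10.
 - Tosylation of the primary hydroxyl should give (3R)-3-hydroxy-3-methyl-11-phenylundecyl 4-methylbenzenesulfonate F11, and KOtBu should close (2R)-2-methyl-2-(8-phenyloctyl)oxetane F12.
 - Opening of F12 by 14 with Yb(OTf)3 in Et2O should give, with inversion, (2R,3S)-6-[(tert-butyldiphenylsilyl)oxy]-3-{[(3S)-1-hydroxy-3-methyl-11-phenylundecan-3-yl]peroxy}-3-methylhexane-1,2-diol F13.
 - NaIO4 should give (2S)-5-[(tert-butyldiphenylsilyl)oxy]-2-{[(3S)-1-hydroxy-3-methyl-11-phenylundecan-3-yl]peroxy}-2-methylpentanal F14.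
 - Methylenation with an excess of ylide 18 should give (3S)-3-{[(3S)-6-[(tert-butyldiphenylsilyl)oxy]-3-methylhex-1-en-3-yl]peroxy}-3-methyl-11-phenylundecan-1-ol F15.
 - MsCl and Et3N should give (3S)-3-{[(3S)-6-[(tert-butyldiphenylsilyl)oxy]-3-methylhex-1-en-3-yl]peroxy}-3-methyl-11-phenylundecyl methanesulfonate F16, and elimination with KOtBu in THF should give 19.

3. Step 10, double methylenation. The ylide or residual base may add to the hindered α-peroxy aldehydes in a way that fragments the C–C bond next to the peroxide, or olefination may stop after one aldehyde. The fallback avoids the aldehydes altogether. It sets out from tetraol 15 and comes back at 19.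
 - MsCl and Et3N should give (2R,3S)-3-{[(2R,3S)-6-[(tert-butyldiphenylsilyl)oxy]-1,2-bis(methanesulfonyloxy)-3-methylhexan-3-yl]peroxy}-3-methyl-11-phenylundecane-1,2-diyl dimethanesulfonate F17.
 - NaI in butan-2-one at 70 °C should displace each primary sulfonate and then trigger iodide-induced 1,2-elimination of the neighbouring secondary sulfonate. This gives both vinyl groups without loss of carbon and should give 19.

Further compounds
F1 | step 11 | ethyl (2E)-3-methyl-7-(trimethylsilyl)hept-2-en-6-ynoate | CCOC(=O)/C=C(\C)CCC#C[Si](C)(C)C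
F2 | step 11 | (2E)-3-methyl-7-(trimethylsilyl)hept-2-en-6-yn-1-ol | OC/C=C(\C)CCC#C[Si](C)(C)C
F3 | step 11 | (2E)-3-methylhept-2-en-6-yn-1-ol | OC/C=C(\C)CCC#C
F4 | step 11 | (2E,6E)-3,6-dimethylocta-2,6-diene-1,8-diol | OC/C=C(\C)CC/C(C)=C/CO
F5 | step 11 | (2S,3S,6S,7S)-2,3:6,7-diepoxy-3,6-dimethyloctane-1,8-diol | OC[C@@H]1O[C@@]1(C)CC[C@]2(C)O[C@H]2CO
F6 | step 11 | (1S,1′S)-1,1′-[(3R,6R)-3,6-dimethyl-1,2-dioxane-3,6-diyl]di(ethane-1,2-diol) | OC[C@H](O)[C@@]1(C)CC[C@](C)([C@@H](O)CO)OO1
F7 | step 11 | (3R,6R)-3,6-dimethyl-1,2-dioxane-3,6-dicarbaldehyde | C[C@]1(C=O)CC[C@](C)(C=O)OO1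
F8 | step 11 | (3R,6R)-3,6-dimethyl-6-[(1Z)-8-phenyloct-1-en-1-yl]-1,2-dioxane-3-carbaldehyde | C[C@]1(/C=C\CCCCCCc2ccccc2)CC[C@](C)(C=O)OO1
F9 | step 11 | (2E)-3-{(3R,6R)-3,6-dimethyl-6-[(1Z)-8-phenyloct-1-en-1-yl]-1,2-dioxan-3-yl}prop-2-enoic acid | C[C@]1(/C=C\CCCCCCc2ccccc2)CC[C@](C)(/C=C/C(=O)O)OO1
F10 | step 8 | (3R)-3-methyl-11-phenylundecane-1,3-diol | OCC[C@](C)(O)CCCCCCCCc1ccccc1
F11 | step 8 | (3R)-3-hydroxy-3-methyl-11-phenylundecyl 4-methylbenzenesulfonate | Cc1ccc(cc1)S(=O)(=O)OCC[C@](C)(O)CCCCCCCCc1ccccc1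
F12 | step 8 | (2R)-2-methyl-2-(8-phenyloctyl)oxetane | C[C@@]1(CCCCCCCCc2ccccc2)CCO1
F13 | step 8 | (2R,3S)-6-[(tert-butyldiphenylsilyl)oxy]-3-{[(3S)-1-hydroxy-3-methyl-11-phenylundecan-3-yl]peroxy}-3-methylhexane-1,2-diol | OCC[C@@](C)(OO[C@@](C)(CCCO[Si](c1ccccc1)(c1ccccc1)C(C)(C)C)[C@H](O)CO)CCCCCCCCc1ccccc1
F14 | step 8 | (2S)-5-[(tert-butyldiphenylsilyl)oxy]-2-{[(3S)-1-hydroxy-3-methyl-11-phenylundecan-3-yl]peroxy}-2-methylpentanal | OCC[C@@](C)(OO[C@@](C)(CCCO[Si](c1ccccc1)(c1ccccc1)C(C)(C)C)C=O)CCCCCCCCc1ccccc1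
F15 | step 8 | (3S)-3-{[(3S)-6-[(tert-butyldiphenylsilyl)oxy]-3-methylhex-1-en-3-yl]peroxy}-3-methyl-11-phenylundecan-1-ol | OCC[C@@](C)(OO[C@@](C)(CCCO[Si](c1ccccc1)(c1ccccc1)C(C)(C)C)C=C)CCCCCCCCc1ccccc1
F16 | step 8 | (3S)-3-{[(3S)-6-[(tert-butyldiphenylsilyl)oxy]-3-methylhex-1-en-3-yl]peroxy}-3-methyl-11-phenylundecyl methanesulfonate | CS(=O)(=O)OCC[C@@](C)(OO[C@@](C)(CCCO[Si](c1ccccc1)(c1ccccc1)C(C)(C)C)C=C)CCCCCCCCc1ccccc1
F17 | step 10 | (2R,3S)-3-{[(2R,3S)-6-[(tert-butyldiphenylsilyl)oxy]-1,2-bis(methanesulfonyloxy)-3-methylhexan-3-yl]peroxy}-3-methyl-11-phenylundecane-1,2-diyl dimethanesulfonate | CS(=O)(=O)OC[C@@H](OS(C)(=O)=O)[C@@](C)(OO[C@@](C)(CCCO[Si](c1ccccc1)(c1ccccc1)C(C)(C)C)[C@H](OS(C)(=O)=O)COS(C)(=O)=O)CCCCCCCCc1ccccc1
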